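We want to know how much product this flask gives at the asked time, how large the excess of left-handed product is, and whether the exchange between the two substrates keeps up with the reaction.

| flask | left-handed substrate | right-handed substrate | reagent | free catalyst | racemization catalyst | added ligand | remark | time |
|---|---|---|---|---|---|---|---|---|
| south-west | 0.18 M | 0.18 M | 0.36 M (fed, over 4.0 h) | 0.90 mM | 0.99 mM | 0.36 mM | run made earlier; the fed solution adds 0.50 times the starting volume |  |
| north | 0.18 M | 0.18 M | 0.36 M (fed, over 4.0 h) | 0.90 mM | 0.99 mM | 0.80 mM | run made earlier; the fed solution adds 0.50 times the starting volume |  |
| north-east | 0.18 M | 0.18 M | 0.36 M (fed, over 4.0 h) | 1.4 mM | 0.99 mM | 0.53 mM | run made earlier; the fed solution adds 0.50 times the starting volume |  |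
| flask | 0.18 M | 0.18 M | 0.360 M (fed, over 4.0 h) | 0.90 mM | 0.99 mM | 0.53 mM | the fed solution adds 0.50 times the starting volume | 15 h |

| run | time / h | left-handed product / % | right-handed product / % |
|---|---|---|---|
| south-west | 3.00 | 39 | 17 |
| south-west | 6.00 | 59 | 29 |
| south-west | 10.0 | 64 | 31 |
| south-west | 12.0 | 65 | 28 |
| north | 1.50 | 20 | 7 |
| north | 4.00 | 47 | 24 |
| north | 8.00 | 61 | 30 |
| north | 12.0 | 60 | 30 |
| north-east | 1.00 | 12 | 8 |
| north-east | 2.00 | 31 | 14 |
| north-east | 5.00 | 56 | 27 |
| north-east | 12.0 | 62 | 32 |

(readings scatter by 1.5 percentage points)

* left-handed product and right-handed product together, in percent of the left-handed substrate and right-handed substrate charged together, at 15 h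
* excess of left-handed product over right-handed product in the product at 15 h
* whether the exchange between left-handed substrate and right-handed substrate keeps pace with the reaction: how far the product's excess at 15 h gets from its value without exchange to its value with instant exchange (above 80% keeps pace, below 20% hardly takes part, else lags behind)

- free catalyst is single-handed; left-handed substrate and right-handed substrate are mirror images of each other, charged as a racemate, each of them at the stated concentration
- amounts are per litre of the starting volume; all of the dose is in the solution fed
- the numbers in the tables scatter with a standard deviation of 1.5 percentage points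
- an excess is below zero if the other one leads

The runs seem to answer at once. Left-handed product reaches 65% of the charge in the south-west run, though left-handed substrate was only 50.0% of it, and the product ratio, left over right, looks steady: 2.22 pooled over the four early readings (up to 3.00 h), 2.07 over the five late ones. Yet those early readings also give another selectivity factor, s, the number of times faster left-handed substrate reacts at equal amounts. Instant exchange makes s the ratio itself; no exchange makes it the ratio of the logarithms of what remains of each substrate, 2.73.

We carry the ceiling, the excess (s−1)/(s+1) that instant exchange holds, taken at the upper s: 46.4%, against 37.8% at the lower. Late readings give 92.6% product and excess 34.8%. The unexchanged floor comes by iteration: guess the leftover of left-handed substrate, subtract, put the answer back. Two rounds give 0.148 shared out and a floor of 7.46%. So the excess gets 70.2% of the way at the upper ceiling and 90.1% at the lower. The lower assumes instant exchange, the thing asked, so we expect less than 80%: lagging.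

The forecast gives 93% (89% to 97%), 35% (31% to 39%) and keeps pace: “so exchange keeps pace”. There it parts from our reckoning.

The flask gives 95.1% and 34.4%, and the exchange lags behind, getting 75% of the way. Its product excess is 40.3% after 1.50 h and 34.2% after 7.50 h.

    reagent + free catalyst + left-handed substrate → free catalyst + left-handed product (k = 6.61 /M²/s)
    reagent + free catalyst + right-handed substrate → free catalyst + right-handed product (k = 2.58 /M²/s)
    left-handed substrate + racemization catalyst ⇌ right-handed substrate + racemization catalyst, rate k3*[racemization catalyst]*[left-handed substrate] forward; the back reaction follows from the equilibrium constant (k = 0.184 /M/s)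
    free catalyst + added ligand ⇌ idle complex (K = 950 /M, k = 0.219 /M/s)
    2 reagent → homo dimer (k = 4.20 × 10⁻⁵ /M/s)

The flask ends 12 percentage points under 46.4%, the ceiling as we read it from the early readings, with their scatter. With reagent cut to 0.090 M, the neighbouring flask holds 25.0% product at the asked time, each substrate at 37.5%, and its excess of 42.2% stands 4.2 points under that same reading of the ceiling.

The readings are simulated for an exercise, and the scatter is random.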